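The summer run, with 1.3 equiv of L, read 6.0% of E at 2.00 h, and the dusk run, with twice as much L at the same temperature, read about half of that, 3.2%, at 2.00 h. Here J is the complex, L the ligand coming in, and E a product that counts as two J. The autumn run at 25 °C adds the time: from 0.417 h to 2.00 h its E grew by a factor of 2.16, and the root of the time ratio is 2.19. So each reading holds at its own temperature: E went as the root of the time in the autumn run at 25 °C, and as one over L between the summer and dusk runs at 10 °C. The summer run itself grew less than the root of the time, by a factor of 1.98 from 0.250 h to 4.00 h against a root of 4.00. Joining the root of the time and one over L at 25 °C, with Z held, is therefore my assumption and not something a run shows.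

| flask | J | L | Z | temperature | remark | time |
|---|---|---|---|---|---|---|
| summer | 0.25 M | 1.3 equiv | 5 equiv | 10 °C | run made earlier |  |
| autumn | 0.25 M | 0.65 equiv | 5 equiv | 25 °C | run made earlier |  |
| dusk | 0.25 M | 2.6 equiv | 5 equiv | 10 °C | run made earlier |  |
| midnight | 0.25 M | 1.3 equiv | 10 equiv | 25 °C | run made earlier |  |
| cedar | 0.25 M | 1.30 equiv | 5.00 equiv |  | everything together at the start at 5 °C, warmed to 25 °C at 2.5 h | 3.0 h |
| birch | 0.25 M | 1.30 equiv (fed, over 2.5 h) | 5.00 equiv |  | the addition at 5 °C, then warmed to 25 °C; the feed brings no volume worth counting | 3.0 h |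
| alder | 0.25 M (fed, over 2.5 h) | 1.30 equiv | 5.00 equiv | 25 °C | all else is in the flask from the start; the feed brings no volume worth counting | 3.0 h |
| oak | 0.25 M | 1.30 equiv | 5.00 equiv | 25 °C | everything together at the start | 3.0 h |

| run | time / h | E / % | G / % |
|---|---|---|---|
| summer | 0.250 | 4.1 | 0 |
| summer | 0.500 | 4.6 | 0.3 |
| summer | 0.833 | 6.0 | 0 |
| summer | 1.33 | 6.7 | 0.6 |
| summer | 2.00 | 6.0 | 0.8 |
| summer | 4.00 | 8.1 | 2.0 |
| autumn | 0.417 | 17.7 | 0.8 |
| autumn | 0.833 | 25.3 | 0.1 |
| autumn | 1.33 | 31.4 | 0 |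
| autumn | 1.50 | 32.8 | 0.5 |
| autumn | 2.00 | 38.3 | 0 |
| autumn | 2.50 | 41.4 | 0.4 |
| dusk | 0.417 | 2.5 | 0.1 |
| dusk | 0.667 | 2.4 | 1.1 |
| dusk | 1.00 | 2.7 | 0.2 |
| dusk | 2.00 | 3.2 | 2.5 |
| dusk | 3.00 | 3.5 | 3.2 |
| dusk | 5.00 | 2.6 | 4.0 |
| midnight | 0.200 | 8.0 | 0.2 |
| midnight | 0.333 | 9.4 | 0 |
| midnight | 0.667 | 13.0 | 0.9 |
| midnight | 1.33 | 18.4 | 1.6 |
| midnight | 2.50 | 25.8 | 2.3 |

(readings scatter by 0.5 percentage points)

- a species is counted by the J in it: one E counts as two

1. the flask that comes out highest in amount of E, in percent of the J charged; "all alike" if 1.5 percentage points covers them all (cedar / birch / alder / oak / all alike)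
2. amount of E at the end, in percent of the J charged, cedar
3. amount of E at the end, in percent of the J charged, birch
4. amount of E at the end, in percent of the J charged, alder
5. amount of E at the end, in percent of the J charged, oak

Take the last autumn reading, 41.4%, and scale it by this rule to 1.30 equiv of L and 3.0 h. You get 22.7%; call this the root-time yield Y. Oak has the Z and temperature of the autumn run, so Y is my figure for oak, and I don't stretch the rule to the cold or fed flasks. Oak's curve then starts steep and bends gently, without a sharp knee: 11.3% by 0.750 h, then 22.7% at 3.0 h. That leaves 77.3% of the J charged outside E, and the rule shows no level by then. At 2.50 h the curve stands at 20.7%, and the midnight run, with twice the Z, read more, 25.8%. That gap may come from the Z or from my assumed scaling with L, so Y stays a figure for oak's Z, and an uncertain one.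

The forecast gives cedar 11%, birch 30%, alder 16% and oak 25%, and names birch as highest: “L is scarce early, so E bursts even in the cold”. Its oak stands above my Y.

The highest flask is oak, at 22.3%, with birch at 19.3%, alder at 11.3% and cedar at 8.27%. Birch held 17.2% of E when it was warmed at 2.50 h. Y, at 22.7%, lies 0.40 percentage points from oak's result.

    J + L ⇌ Z + Q (K = 42.0, k = 0.0110 /M/s, Ea = 59.0 kJ/mol, ΔH = −31.0 kJ/mol)
    Q + L ⇌ Z + D (K = 4.80, k = 9.40 × 10⁻⁴ /M/s, Ea = 65.0 kJ/mol, ΔH = −70.0 kJ/mol)
    D + L ⇌ Z + G (K = 2.00, k = 0.00460 /M/s, Ea = 69.0 kJ/mol, ΔH = 15.0 kJ/mol)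
    G + L ⇌ Z + X (K = 76.0, k = 0.0850 /M/s, Ea = 50.0 kJ/mol, ΔH = −1.00 kJ/mol)
    2 J → E (k = 8.60 × 10⁻⁴ /M/s, Ea = 75.0 kJ/mol)
    (constants at 25 °C)

Now take oak with 0.330 equiv of L: Y scaled to that charge gives 89.4%. The computed flask gives 61.2%, with 19% of the J charged still unbound at the end.

Readings and results were computed from invented constants, noise included.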